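Sunday's run had c(protic impurity) = 0.75 M against 1.5 M in Friday's, and twice the c(starting material), yet at 50.0 min Sunday's gave 20.1% target and Friday's 20.0%. So I took percent of charge as a measure that carries over to the new flask.

| flask | starting material | protic impurity | remark | time |
|---|---|---|---|---|
| Friday's | 0.75 M | 1.5 M | run made earlier |  |
| Tuesday's | 1.1 M | 1.5 M | run made earlier |  |
| Sunday's | 1.5 M | 0.75 M | run made earlier |  |
| flask | 1.5 M | 1.50 M |  | 1.0 h |

| run | time / min | isomer of the product / % | target / % |
|---|---|---|---|
| Friday's | 6.00 | 2.7 | 3.3 |
| Friday's | 15.0 | 6.2 | 8.7 |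
| Friday's | 20.0 | 8.8 | 10.5 |
| Friday's | 30.0 | 11.2 | 13.7 |
| Friday's | 40.0 | 13.8 | 16.8 |
| Friday's | 50.0 | 14.8 | 20.0 |
| Tuesday's | 2.50 | 1.4 | 1.7 |
| Tuesday's | 8.00 | 3.5 | 5.2 |
| Tuesday's | 15.0 | 5.4 | 8.6 |
| Tuesday's | 20.0 | 7.8 | 10.6 |
| Tuesday's | 30.0 | 11.4 | 13.5 |
| Tuesday's | 40.0 | 13.0 | 17.0 |
| Tuesday's | 50.0 | 14.5 | 19.6 |
| Sunday's | 10.0 | 4.5 | 5.0 |
| Sunday's | 20.0 | 8.1 | 10.8 |
| Sunday's | 30.0 | 11.9 | 14.1 |
| Sunday's | 40.0 | 14.2 | 17.8 |
| Sunday's | 50.0 | 15.5 | 20.1 |

(standard deviation of a reading: 0.5 percentage points)

- the earlier runs were read with a standard deviation of 0.5 percentage points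

- share of isomer of the product in isomer of the product plus target at 1.5 min
- share of isomer of the product in isomer of the product plus target at 1.0 h
- which of isomer of the product and target there is more of at 1.0 h

My estimate rested on the lead ratio, a ratio of amounts read at one time and not a ratio of rates: target divided by isomer of the product, each summed over the earlier runs at 50.0 min. It came to 1.33, which puts target ahead and gives an isomer share of 42.9%.

But the ratio might drift. The earliest readings of the runs, pooled, gave 1.16, a share of 46.3%. The gap between the ratios is 14.7%, while the early isomer sum alone is uncertain by 10.1% of itself, so I could not prove a drift. I still committed to the early share for 1.5 min and the late one for 1.0 h, although the readings stop before that hour.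

Could the lead flip? The ratio exceeds one by 33.0%, and the scatter of the late isomer sum is 1.93% of it, so that objection fell away.

The forecast gave 44.5% (41.5% to 47.5%) early and 43.5% (41% to 45.5%) at the end, with target ahead, calling the shares “flat within noise, which fits parallel formation with a fixed selectivity”. My early share stood above its value.

The flask gave 45.9% and 42.9%, with target ahead.

    starting material ⇌ target (K = 0.970, k = 0.00610 min⁻¹)
    starting material ⇌ isomer of the product (K = 0.500, k = 0.00520 min⁻¹)
    starting material + protic impurity → quenched substrate (k = 7.70 × 10⁻⁴ M⁻¹ min⁻¹)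

At 0.369 h the flask's starting material had a half-life of 1.9 h by the forward step to target and 2.2 h by the forward step to isomer of the product, but 10 h by the loss with protic impurity to quenched substrate, which is slower than either. At 1.00 h the flask held 4.99% quenched substrate. Dividing its 22.1% target by the lead ratio gives 16.6% isomer of the product, and it held 16.6%. In the neighbour flask with 0.90 M of protic impurity, 22.4% target gives 16.8% by the same division, and that flask held 16.9%.

(The numbers in the tables are calculated for substances that don't exist.)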